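## The problem

The target is a tricyclic diester built on a verbenone-type bicyclo[3.1.1]hept-3-en-2-one. Ring A is the six-membered ring C5–C6–C7–C8–C9–C10 (C7 ketone, C8=C9, methyl on C9), the cyclobutane is C5–C6–C11–C10, and the chain C4–C3–C2–C1 joins the two one-carbon bridges C5 and C11 into a seven-membered ring B. Four of the six stereocentres (C5, C6, C10, C11) lie in the cage and depend on one another: ring B can only span the two exo positions, so H5 and the C11 methyl must flank the enone bridge, and one centre of known configuration fixes all four. C1 and C3 are carbinols on ring B, trans to each other, each beside a quaternary carbon (C11, C4); the cage does not control them. The cyclobutane next to an enone tolerates no cation at C10 or C11 (pinane-type rearrangement), the tiglate can isomerise, and the senecioate deconjugates with base, so both esters belong late and C10 must be handled by radical chemistry only. The enabling feature is that ring A, its C9 methyl and the methyl-bearing C11 on C6 form the carvone skeleton once the carbonyl is placed at C10 instead of C7. C11 is then 1,3 to the carbonyl carbon, so a C11 radical can close the four-membered ring on C10, and if it is made from a C11–C1 epoxide the oxygen stays on C1 where the tiglate is needed. The price is an oxygen at C10 instead of C7, which has to be moved afterwards.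

## Retrosynthesis

**Ester C–O bonds.** The senecioate is cut first (28 ⇒ alcohol 25 + acid 26) and the tiglate second (21 ⇒ diol 19 + tigloyl chloride 20). In 19 the C1 hydroxyl is the only one that acylates easily, so the final tiglate doubles as its protecting group, and C3 stays silylated until 24. The forward steps must not isomerise either unsaturated acyl group.

**C7=O.** Enone 24 is traced to alkene 23 by removing the C7 carbonyl. Carrying a C7 oxygen through the radical step would offer the C11 radical a second acceptor. The forward reaction is the pinene-to-verbenone allylic oxidation and must choose the C7 methylene over the C9 methyl and the ester allylic positions.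

**C10–H.** 23 comes from oxalate 22 and tertiary alcohol 21. A bridgehead cyclobutanol can be neither ionised nor eliminated, so only a radical C–O cleavage is considered. This is the cost of using a ketone as radical acceptor, and the bridgehead cannot lose its configuration.

**C10–C11 (key).** Diol 19 is opened to the cis-fused epoxy enone 16. Against cutting C5–C6 and C10–C11 together, or cutting C4–C5, this single cut leaves ring B intact, so the strained bond is formed last and inside a frame that dictates C10 and C11. The precursor has one ring fewer and only the centres C1, C3, C5 and C6 to supply. The forward step must close a four-membered ring on a carbonyl carbon in preference to the enone β-carbon C8.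

**Epoxide C–O and C5–H.** 16 comes from alkene 15 by epoxidation on the convex face. 15 is the C5 epimer of the trans-fused enone 13 and is reached by kinetic protonation of the ring-fusion enolate 14. This inserts one step but makes the cis fusion, which the cyclisation requires, independent of how C5 was first formed.

**C1=C11.** Ring B of 13 is opened at the trisubstituted alkene to diene 12. Metathesis onto the isopropenyl group uses the carvone side chain as it stands, whereas an aldol or alkylative closure would need extra functionality at C1.

**C2–C3.** 12 is the silyl ether of homoallylic alcohol 11, cut to aldehyde 8 and allylboronate 9. The aldehyde has no α-hydrogen and the new carbinol is the remote centre C3, so catalyst control is asked for.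

**C4–C5.** 8 arises by a Nef reaction from nitro ketone 5, which is cut at C4–C5 to (R)-carvone 1 and nitroalkene 2. The Michael addition makes the quaternary C4 and delivers C3 at the aldehyde oxidation level; carvone supplies C6 and with it the absolute configuration.

## Roads not taken

**Alternative 1:** The enone C8=C9 bond is cut back to the meso 1,3-diacetylcyclobutane A1, already bridged by ring B with a C3 ketal. A chiral primary amine would form an enamine from one acetyl group and condense it with the other to give enone A2.
- Merits: four cage stereocentres arise catalytically from an achiral precursor, and the enone arrives at its final oxidation level. In this respect it is better than the chosen plan, which spends steps 10 to 12 on moving oxygen from C10 to C7.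
- Weak points: the mirror plane of A1 forbids an oxygen at C1, so A2 carries a C1 methylene that has no handle for later oxidation. A1 already contains the bridged cyclobutane, so the hardest bond construction is only postponed. The condensation must close a strained bicyclo[3.1.1]heptenone against retro-aldol cleavage.
- Comparison: the chosen plan keeps the C1 oxygen from the epoxide and takes its absolute configuration from carvone. It pays with a redox detour.

**Alternative 2:** C5–C6 and C10–C11 are cut together. Dehydrochlorination of dienoyl chloride A3 with Et3N and intramolecular [2+2] addition of the ketene function across the C6=C11 alkene would give cyclobutanone A4.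
- Merits: this is the classical entry to bicyclo[3.1.1]heptan-6-ones, it needs no reagent beyond base, and the alkene geometry sets C11. Its precedent for the ring-forming event is firmer than that of a 4-exo radical closure.
- Weak points: facial control rests on one open-chain stereocentre (C1). C5 arrives as a ketone, so ring B must be closed by adding a fully substituted C4 enolate to a cyclobutanone, followed by a tertiary deoxygenation at C5. The exocyclic methylene must be moved into the ring before C7 is oxidised.
- Comparison: the chosen plan closes ring B first by a reliable metathesis and lets that ring fix C5 and C11. It accepts the less precedented closure in exchange.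

**Alternative 3:** C4–C5 is cut. Rh2(OAc)4 would decompose diazo β-keto ester A5, and the C4 carbenoid would insert into the C5–H bond to give β-keto ester A6.
- Merits: the bicyclo[3.1.1]heptene is present from the start with C10–H in place, so no deoxygenation is needed, and the C3 carbonyl and C1 oxygen are already positioned. Here it is better than the chosen plan.
- Weak points: such carbenoids favour five-membered-ring insertion; a seven-membered closure into a cyclobutane C–H bond of high s-character competes poorly with cyclopropanation of C8=C9 and insertion next to the silyloxy group. The ester must then be turned into the second methyl of C4 over several steps. A5 needs a stereodefined quaternary C11 that is itself hard to make.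
- Comparison: the chosen plan makes C4 in its first step and confines its uncertainty to one step with a direct model.

Key step: step 8

Remark: atoms keep the target numbers C1–C11 in every intermediate; the C5 configuration formed in step 1 is immaterial because C5 is set again in step 6.

## Route

Step 1
Reactants: 1 (R)-carvone; 2 2-methyl-1-nitroprop-1-ene
Product: 5 trans nitro ketone (5R,6R)-2-methyl-6-(2-methyl-1-nitropropan-2-yl)-5-(prop-1-en-2-yl)cyclohex-2-en-1-one, via lithium dienolate of carvone 3 (not isolated), via lithium nitronate of the adduct 4 (not isolated)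
Conditions: LiN(iPr)2, THF, −78 °C; 2, −78 °C; AcOH, −78 °C
Reagents that add atoms: none
Why: Kinetic deprotonation gives the cross-conjugated α′-enolate, which adds in a Michael reaction to the β,β-disubstituted carbon of the nitroalkene and creates quaternary C4; attack anti to the isopropenyl group should give the trans isomer, and the cold quench stops the nitronate before it can add to C8.

Step 2
Reactants: 5
Product: 8 trans keto aldehyde 2-methyl-2-[(1R,6R)-3-methyl-2-oxo-6-(prop-1-en-2-yl)cyclohex-3-en-1-yl]propanal, via sodium nitronate 6 (not isolated), via N–H aldimine 7 (not isolated)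
Conditions: NaOMe, MeOH, 0 °C; then aq. TiCl3, NH4OAc, THF, rt
Reagents that add atoms: water, O
Why: Reductive Nef reaction: trivalent titanium reduces the nitronate to the imine, which hydrolyses in the buffered medium; C4 is quaternary, so the aldehyde can neither enolise nor close to a furan, and the enone and isopropenyl group are not reduced.

Step 3
Reactants: 8; 9 allylboronic acid pinacol ester
Product: 11 homoallylic alcohol (5R,6R)-6-[(3R)-3-hydroxy-2-methylhex-5-en-2-yl]-2-methyl-5-(prop-1-en-2-yl)cyclohex-2-en-1-one, via pinacol borate of the alcohol 10 (not isolated)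
Conditions: (R)-TRIP [(R)-3,3′-bis(2,4,6-triisopropylphenyl)-1,1′-binaphthyl-2,2′-diyl hydrogen phosphate] (5 mol %), toluene, −30 °C; aq. work-up
Reagents that add atoms: none
Why: Chiral phosphoric acid-catalysed allylboration through a chair six-membered transition state; the catalyst antipode is chosen for Re-face delivery, which gives 3R, and the boronate adds only to the aldehyde, not to the hindered enone.

Step 4
Reactants: 11
Product: 12 C3 tert-butyldimethylsilyl ether of 11
Conditions: TBSOTf, 2,6-lutidine, CH2Cl2, −78 to 0 °C
Reagents that add atoms: tert-butyldimethylsilyl trifluoromethanesulfonate, CC(C)(C)[Si](C)(C)OS(=O)(=O)C(F)(F)F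
Why: The neopentyl-type alcohol needs the silyl triflate; at low temperature with a hindered pyridine base the ketone is not enol-silylated.

Step 5
Reactants: 12
Product: 13 trans-fused bicyclic enone (ring B closed through C1=C11; H5 trans to H6; 3R,5R,6R)
Conditions: second-generation Grubbs catalyst (H2IMes)(PCy3)Cl2Ru=CHPh (5 mol %), CH2Cl2, 40 °C
Reagents that add atoms: none
Why: Ring-closing metathesis: the catalyst loads on the terminal allyl alkene and closes onto the isopropenyl group to a trisubstituted cycloheptene; the two arms are gauche on ring A, and the electron-poor trisubstituted enone alkene does not take part.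

Step 6
Reactants: 13
Product: 15 cis-fused bicyclic enone (C5 epimer of 13; 3R,5S,6R), via lithium ring-fusion enolate 14 (not isolated)
Conditions: LiN(iPr)2, THF, −78 °C; then AcOH in THF, −78 °C
Reagents that add atoms: none
Why: The axial C5–H is removed kinetically at the α′ position; in enolate 14 ring B (C11 and C3) lies on one face of the enolate plane, so the proton arrives from the other face, syn to H6, as is usual for kinetic protonation of ring-fusion enolates, which give cis-fused ketones.

Step 7
Reactants: 15
Product: 16 cis-fused epoxy enone (C11–C1 epoxide on the face of H5 and H6; 1R,3R,5S,6R,11S)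
Conditions: mCPBA, NaHCO3, CH2Cl2, 0 °C
Reagents that add atoms: 3-chloroperoxybenzoic acid, OOC(=O)c1cccc(Cl)c1
Why: Prilezhaev epoxidation picks the electron-rich trisubstituted alkene over the enone and should attack the convex face of the cis-fused bicycle, anti to the C3 silyloxy group; this places the oxygen on C1 with the configuration of the target.

Step 8
Reactants: 16
Product: 19 tricyclic diol (C1 OH; bridgehead C10 OH; C3 OTBS; configuration of the target), via C11 radical carrying the C1 titanium alkoxide 17 (not isolated), via bis(titanium alkoxide) 18 (not isolated)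
Conditions: Cp2TiCl2 (2.5 equiv), Zn, THF, rt, slow addition of 16; then aq. NaH2PO4
Reagents that add atoms: none
Why: Cp2TiCl (trivalent titanium) transfers one electron to the epoxide, which opens at its more substituted carbon to the tertiary C11 radical 17 while the oxygen stays on C1 as a tetravalent titanium alkoxide. The radical adds to the titanium-bound C10 carbonyl carbon and a second Cp2TiCl ends the sequence as alkoxide 18, so the otherwise reversible closure is not undone; hydrolysis gives 19. The closest known reaction is the reductive cyclisation of γ,δ-epoxy ketones with this reagent, carvone 8,9-epoxide included, where the carbonyl carbon is taken in preference to the enone β-carbon. One ring closes, the cyclobutane C5–C6–C11–C10, in the 4-exo-trig mode. The C10 hydroxyl can only point outward from the bridgehead, and at C11 the C1 arm is tied to C5 through ring B and must stay exo, which puts the methyl over the C7–C9 bridge; both new centres are set by the ring system. C1 is untouched and keeps the epoxide configuration. The step needs attack at C10 and not at C8: the cis fusion of 16 lets C11 sit axial on ring A next to C10, and titanium binds and activates the carbonyl oxygen.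

Step 9
Reactants: 19; 20 tigloyl chloride [(E)-2-methylbut-2-enoyl chloride]
Product: 21 C1 tiglate of 19 (C10 OH free)
Conditions: pyridine, DMAP, CH2Cl2, 0 °C to rt
Reagents that add atoms: none
Why: Acylation of the secondary C1 hydroxyl in the presence of the tertiary bridgehead one; the acid chloride has no α-hydrogen, so no ketene forms and the E geometry is kept.

Step 10
Reactants: 21
Product: 22 C10 methyl oxalate of 21
Conditions: ClC(O)CO2Me, pyridine, DMAP, CH2Cl2, 0 °C to rt
Reagents that add atoms: methyl chlorooxoacetate, COC(=O)C(=O)Cl
Why: The very electrophilic chlorooxoacetate acylates tertiary alcohols and gives the standard radical precursor for their deoxygenation without base strong enough to move the tiglate.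

Step 11
Reactants: 22
Product: 23 C10-deoxy tiglate (C10–H; C7 methylene; C8=C9)
Conditions: Bu3SnH, AIBN (cat.), toluene, 110 °C
Reagents that add atoms: none
Why: Barton–McCombie-type deoxygenation of a tertiary methyl oxalate: the stannyl radical adds to the oxalate, the C10–O bond breaks, and the bridgehead radical, which can neither eliminate nor open, takes hydrogen at the position the oxygen held.

Step 12
Reactants: 23
Product: 24 tricyclic enone (C7 ketone; C1 tiglate; C3 OTBS)
Conditions: CrO3, 3,5-dimethylpyrazole, CH2Cl2, −20 °C
Reagents that add atoms: chromium trioxide, O=[Cr](=O)=O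
Why: Allylic oxidation by the hexavalent chromium–pyrazole complex, the conversion that turns α-pinene into verbenone; C7 is the only secondary allylic position, the bridgehead C10–H is orthogonal to the π system, and the methyl groups react more slowly.

Step 13
Reactants: 24
Product: 25 C3 alcohol (24 without the silyl group)
Conditions: HF·pyridine, THF, 0 °C to rt
Reagents that add atoms: none
Why: Fluoride-assisted cleavage of the Si–O bond under weakly acidic conditions, which spare the enone and the tiglate and do not promote acyl migration.

Step 14
Reactants: 25; 26 3-methylbut-2-enoic acid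
Product: 28 target diester CNP0277258.1, via senecioic 2,4,6-trichlorobenzoic anhydride 27 (not isolated)
Conditions: 26, 2,4,6-Cl3C6H2COCl, Et3N, THF, rt; then 25, DMAP, toluene, rt to 50 °C
Reagents that add atoms: none
Why: Yamaguchi esterification: DMAP attacks the less hindered carbonyl of the mixed anhydride and transfers the senecioyl group to the hindered C3 hydroxyl; amine is consumed before the alcohol is added, which limits deconjugation.

## Compound list

1 | (R)-carvone | CC1=CC[C@H](CC1=O)C(C)=C | starting material
2 | 2-methyl-1-nitroprop-1-ene | CC(C)=C[N+](=O)[O-] | starting material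
3 | lithium dienolate of carvone (C5=C10) | CC1=CC[C@@H](C(C)=C)C=C1O[Li] | intermediate
4 | lithium nitronate of the Michael adduct | O=C1C(C)=CC[C@@H](C(C)=C)[C@@H]1C(C)(C)C=[N+]([O-])O[Li] | intermediate
5 | trans nitro ketone, (5R,6R)-2-methyl-6-(2-methyl-1-nitropropan-2-yl)-5-(prop-1-en-2-yl)cyclohex-2-en-1-one | O=C1C(C)=CC[C@@H](C(C)=C)[C@@H]1C(C)(C)C[N+](=O)[O-] | intermediate
6 | sodium nitronate of 5 | O=C1C(C)=CC[C@@H](C(C)=C)[C@@H]1C(C)(C)C=[N+]([O-])[O-].[Na+] | intermediate
7 | N–H aldimine of 8 | O=C1C(C)=CC[C@@H](C(C)=C)[C@@H]1C(C)(C)C=N | intermediate
8 | trans keto aldehyde, 2-methyl-2-[(1R,6R)-3-methyl-2-oxo-6-(prop-1-en-2-yl)cyclohex-3-en-1-yl]propanal | O=C1C(C)=CC[C@@H](C(C)=C)[C@@H]1C(C)(C)C=O | intermediate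
9 | allylboronic acid pinacol ester | C=CCB1OC(C)(C)C(C)(C)O1 | starting material
10 | pinacol borate of 11 | O=C1C(C)=CC[C@@H](C(C)=C)[C@@H]1C(C)(C)[C@H](OB2OC(C)(C)C(C)(C)O2)CC=C | intermediate
11 | homoallylic alcohol, (5R,6R)-6-[(3R)-3-hydroxy-2-methylhex-5-en-2-yl]-2-methyl-5-(prop-1-en-2-yl)cyclohex-2-en-1-one | O=C1C(C)=CC[C@@H](C(C)=C)[C@@H]1C(C)(C)[C@H](O)CC=C | intermediate
12 | C3 tert-butyldimethylsilyl ether of 11 | O=C1C(C)=CC[C@@H](C(C)=C)[C@@H]1C(C)(C)[C@H](O[Si](C)(C)C(C)(C)C)CC=C | intermediate
13 | trans-fused bicyclic enone (ring A enone fused at C5–C6 to ring B with C1=C11, 11-methyl, 4,4-dimethyl, 3R silyloxy; 5R,6R) | O=C1C(C)=CC[C@@H]2[C@@H]1C(C)(C)[C@H](O[Si](C)(C)C(C)(C)C)CC=C2C | intermediate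
14 | lithium ring-fusion enolate (C5=C10) | CC1=CC[C@H]2C(C)=CC[C@@H](O[Si](C)(C)C(C)(C)C)C(C)(C)C2=C1O[Li] | intermediate
15 | cis-fused bicyclic enone (C5 epimer of 13; 3R,5S,6R) | O=C1C(C)=CC[C@@H]2[C@H]1C(C)(C)[C@H](O[Si](C)(C)C(C)(C)C)CC=C2C | intermediate
16 | cis-fused epoxy enone (C11–C1 epoxide syn to H5 and H6; 1R,3R,5S,6R,11S) | O=C1C(C)=CC[C@@H]2[C@H]1C(C)(C)[C@H](O[Si](C)(C)C(C)(C)C)C[C@H]3O[C@@]23C | intermediate
17 | C11 radical with the C1 oxygen bound to Cp2TiCl | O=C1C(C)=CC[C@@H]2[C@H]1C(C)(C)[C@H](O[Si](C)(C)C(C)(C)C)C[C@@H](O[Ti](Cl)(C3C=CC=C3)C3C=CC=C3)[C]2C | intermediate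
18 | bis(titanium alkoxide) of 19 (C1–O and C10–O bound to Cp2TiCl) | Cl[Ti](C4C=CC=C4)(C4C=CC=C4)O[C@@H]1C[C@@H](O[Si](C)(C)C(C)(C)C)C(C)(C)[C@@H]2[C@H]3CC=C(C)[C@]2(O[Ti](Cl)(C4C=CC=C4)C4C=CC=C4)[C@]31C | intermediate
19 | tricyclic diol (C1 OH, bridgehead C10 OH, C3 OTBS, C8=C9) | O[C@@H]1C[C@@H](O[Si](C)(C)C(C)(C)C)C(C)(C)[C@@H]2[C@H]3CC=C(C)[C@]2(O)[C@]31C | intermediate
20 | tigloyl chloride, (E)-2-methylbut-2-enoyl chloride | C/C=C(\C)C(=O)Cl | starting material
21 | C1 tiglate of 19 | C/C=C(\C)C(=O)O[C@@H]1C[C@@H](O[Si](C)(C)C(C)(C)C)C(C)(C)[C@@H]2[C@H]3CC=C(C)[C@]2(O)[C@]31C | intermediate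
22 | C10 methyl oxalate of 21 | C/C=C(\C)C(=O)O[C@@H]1C[C@@H](O[Si](C)(C)C(C)(C)C)C(C)(C)[C@@H]2[C@H]3CC=C(C)[C@]2(OC(=O)C(=O)OC)[C@]31C | intermediate
23 | C10-deoxy tiglate | C/C=C(\C)C(=O)O[C@@H]1C[C@@H](O[Si](C)(C)C(C)(C)C)C(C)(C)[C@@H]2[C@H]3CC=C(C)[C@@H]2[C@]31C | intermediate
24 | tricyclic enone (C7 ketone, C1 tiglate, C3 OTBS) | C/C=C(\C)C(=O)O[C@@H]1C[C@@H](O[Si](C)(C)C(C)(C)C)C(C)(C)[C@@H]2[C@H]3C(=O)C=C(C)[C@@H]2[C@]31C | intermediate
25 | C3 alcohol | C/C=C(\C)C(=O)O[C@@H]1C[C@@H](O)C(C)(C)[C@@H]2[C@H]3C(=O)C=C(C)[C@@H]2[C@]31C | intermediate
26 | 3-methylbut-2-enoic acid | CC(C)=CC(=O)O | starting material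
27 | senecioic 2,4,6-trichlorobenzoic anhydride | CC(C)=CC(=O)OC(=O)c1c(Cl)cc(Cl)cc1Cl | intermediate
28 | CNP0277258.1 (C1 tiglate, C3 senecioate) | C/C=C(\C)C(=O)O[C@@H]1C[C@@H](OC(=O)C=C(C)C)C(C)(C)[C@@H]2[C@H]3C(=O)C=C(C)[C@@H]2[C@]31C | target

## Step count and risks

Total step count: 14. Longest linear sequence: 14 steps from (R)-carvone 1.

**Step 8 (key step).** The tertiary radical may be lost by hydrogen transfer to a second titanium centre, or by reduction, before the strained 4-exo closure occurs; addition to C8 is the second concern. The fallback sets out from 16, which Cp2TiCl converts by exactly that hydrogen loss into the exo-methylene allylic alcohol F1. The same C11 radical is then regenerated from F1 by hydrogen-atom transfer from an iron hydride (Fe(acac)3, PhSiH3, EtOH, 60 °C), a known way to add alkene-derived tertiary radicals to ketones, in which an unproductive radical largely returns to the alkene. It comes back to the route at 19.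

**Step 1.** The enolate may take a proton from a methyl group of 2 (allyl nitronate formation) instead of forming the C4–C5 bond, or the nitronate may add on to C8. The fallback sets out from 1, which is converted into its trimethylsilyl dienol ether F2 (LiN(iPr)2, Me3SiCl). F2 adds to 2 in a Mukaiyama–Michael reaction promoted by TiCl2(OiPr)2 in CH2Cl2 at −78 °C, without any free base, and returns at 5.

**Step 2.** The reduction may stall at the oxime, which for a neopentyl aldoxime hydrolyses slowly, or the nitronate may add to C8 before it is reduced. The fallback sets out from 5 and uses the solvolytic Nef reaction: the nitronate is run into H2SO4/MeOH at −40 °C to give the dimethyl acetal F3, which aqueous oxalic acid in THF hydrolyses, returning at 8.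

**Step 6.** Deprotonation may occur at C7 in competition with the hindered C5–H, or the proton may be delivered with poor facial selectivity. The fallback sets out from 13 and equilibrates it with DBU in toluene; both ring fusions are expected to be populated, because the cis isomer relieves the eclipsing between C7 and the C11 methyl. 15 is separated and 13 recycled, so the detour makes no new compound (F0) and returns at 15.

**Step 11.** Cleavage of the C10–O bond to a strained bridgehead radical may be slow, so that stannyl radicals add to the tiglate or the oxalate is merely reduced back to the alcohol. The fallback sets out from 21, which oxalyl chloride converts into the chlorooxalate F4. The sodium salt of N-hydroxypyridine-2-thione then gives the mixed oxalate thiohydroxamate F5, and visible light with tert-butyl thiol releases the C10 radical by loss of two molecules of CO2, the thiol supplying the hydrogen. It returns at 23.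

## Further compounds

F1 | step 8 | exo-methylene allylic alcohol (C1 OH, C11=CH2, cis-fused enone) | O=C1C(C)=CC[C@@H]2[C@H]1C(C)(C)[C@H](O[Si](C)(C)C(C)(C)C)C[C@@H](O)C2=C
F2 | step 1 | trimethylsilyl dienol ether of carvone | CC1=CC[C@@H](C(C)=C)C=C1O[Si](C)(C)C
F3 | step 2 | dimethyl acetal of 8 | O=C1C(C)=CC[C@@H](C(C)=C)[C@@H]1C(C)(C)C(OC)OC
F0 | step 6 | none | none
F4 | step 11 | C10 chlorooxalate of 21 | C/C=C(\C)C(=O)O[C@@H]1C[C@@H](O[Si](C)(C)C(C)(C)C)C(C)(C)[C@@H]2[C@H]3CC=C(C)[C@]2(OC(=O)C(Cl)=O)[C@]31C
F5 | step 11 | C10 oxalate thiohydroxamate of 21 | C/C=C(\C)C(=O)O[C@@H]1C[C@@H](O[Si](C)(C)C(C)(C)C)C(C)(C)[C@@H]2[C@H]3CC=C(C)[C@]2(OC(=O)C(=O)ON4C=CC=CC4=S)[C@]31C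
A1 | alternative 1 | meso diacetyl cyclobutane with ring B and C3 ketal | C1CC2(OCCO2)C(C)(C)[C@@H]3[C@@H](C(C)=O)[C@@]1(C)[C@H]3C(C)=O
A2 | alternative 1 | tricyclic enone with C3 ketal | C1CC2(OCCO2)C(C)(C)[C@@H]3[C@H]4C(=O)C=C(C)[C@@H]3[C@]41C
A3 | alternative 2 | (2E,6E)-dienoyl chloride with C1 silyloxy and C3 ketal side chain | O=C(Cl)/C=C(\C)CC/C=C(\C)[C@H](O[Si](C)(C)C(C)(C)C)CC1(OCCO1)C(C)C
A4 | alternative 2 | 2-methylenebicyclo[3.1.1]heptan-6-one with the C11 side chain | O=C1[C@H]2CCC(=C)[C@@H]1[C@@]2(C)[C@H](O[Si](C)(C)C(C)(C)C)CC3(OCCO3)C(C)C
A5 | alternative 3 | α-diazo β-keto ester on the bicyclo[3.1.1]heptene | C[C@]1([C@H](O[Si](C(C)C)(C(C)C)C(C)C)CC(=O)C(=[N+]=[N-])C(=O)OC)[C@H]2C[C@@H]1C(C)=CC2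
A6 | alternative 3 | tricyclic β-keto ester | CC(C)[Si](C(C)C)(C(C)C)O[C@@H]1CC(=O)[C@@H](C(=O)OC)[C@@H]2[C@H]3CC=C(C)[C@@H]2[C@]31C
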